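## Structural features

The target 14 is a single six-membered carbocycle in which C1 is the ketone carbon, C2=C3 the conjugated alkene, C4 and C6 methylene groups, and C5 a fully substituted carbinol carbon that carries the hydroxyl and an unbranched nonadecyl chain. C5 is the only stereocentre (S) and has no stereogenic neighbour. Its two ring arms differ only at a distance (CH2–C=O against CH2–CH=), so no adjacent group can set it by induction. The hydroxyl is β to the ketone, so acid, base or heat can dehydrate the ring towards a phenol or open it by retro-aldol cleavage, and the enone should therefore be unveiled last and under neutral conditions. The chain is chemically inert but makes the intermediates waxy, so polar handles help purification. The real difficulty is the absolute configuration of the tertiary alcohol together with the placement of carbonyl and alkene on defined sides of it. The key step exploits a mapping onto (−)-quinic acid 1, in which C5 with its oxygen and both CH2 flanks is C1 of 1, the oxidized C1–C2–C3 run is the hydroxylated C5–C4–C3 of 1, and the carboxyl carbon becomes C1′ of the chain. In 1 the C1 hydroxyl is cis to the C3/C4 diol and trans to the lactone-forming C5 hydroxyl, so turning C5 into the carbonyl and C3/C4 into the alkene leads to the S configuration.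

## Logic of the disconnections

14 ⇒ 13. No skeletal bond is cut; the C1=O double bond is taken back to the C–H and O–H bonds of a secondary allylic alcohol. The reason is the fragile β-hydroxy enone, which should appear only in the final operation. The gain is that all earlier intermediates are robust alcohols and ethers. The forward step must oxidize the allylic carbinol without touching the tertiary one and without inducing loss of water.

13 ⇒ 12. The O–H bond of the allylic oxygen is exchanged for an O–Si bond. This oxygen must stay distinguishable from the tertiary oxygen and from the two oxygens that are removed. The gain is a fully differentiated oxygen pattern. The silyl group must survive aqueous acid and 110 °C and still leave with fluoride.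

12 ⇒ 11 ⇒ 10. The C2=C3 double bond (target numbering) is taken back to two C–O single bonds, first tied into a cyclic thiocarbonate in 11, then free as a cis-diol in 10. Stereospecific syn-deoxygenation of a cis-diol fixes the alkene position next to the future carbonyl carbon without ambiguity. The gain is that two sp2 carbons become oxygenated carbons that the chiral pool supplies. The thiocarbonate must close only on the cis pair, and the fragmentation must spare the tertiary alcohol.

10 ⇒ 9. The two diol O–H bonds are exchanged for the two acetal C–O bonds of an isopropylidene group. This group goes selectively onto the only cis-diol of 1 and is inert to organometallic reagents. The gain is a precursor without acidic hydrogen on these oxygens. The forward hydrolysis must leave the silyl ether in place.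

9 ⇒ 6 + 8, and 8 ⇒ 7. The C1′–C2′ bond of the chain is cut and the tertiary oxygen is reconnected to C1′ as an oxirane. The bond lies next to the stereocentre but not at it, so forming it cannot disturb the configuration. The gain is the largest in the route: the C18 part separates as a commercial halide and the chiral part shrinks to a seven-carbon oxygenated ring. The forward step needs attack at the oxirane CH2 only, and no Lewis-acid isomerization of the oxirane.

6 ⇒ 5 ⇒ 4 ⇒ 3. The oxirane O–C7 bond is cut to a tertiary alcohol and a primary sulfonate (5), then the O–Si bond (4), then the O–S bond (3). Closing the oxirane through the primary carbon leaves the C1–O bond intact. Silylation precedes closure so that the C5 oxygen cannot displace the sulfonate. The gain is a triol with one primary, one secondary and one tertiary hydroxyl. The forward steps need selective primary sulfonylation and selective secondary silylation.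

3 ⇒ 2 ⇒ 1. The two C–H bonds of the CH2OH group are taken back to a lactone carbonyl with the acyl–O5 bond re-formed (2); then the lactone C–O bond and the two acetal C–O bonds are cut (1). Lactone and acetonide together sort the three secondary hydroxyls of 1 into a protected cis pair and a single trans one. The gain is a cheap, enantiopure starting material. The forward steps need a one-pot acetalization–lactonization and a hydride reduction that spares the acetal.

## Other disconnections considered

Alternative 1: The ring bonds C1–C2 and C3–C4 of 14 are cut. C2 and C3 leave as acetylene A2, and the remainder contracts to 3-(tert-butyldimethylsilyloxy)-3-nonadecylcyclobutan-1-one A1, an achiral ketone with a mirror plane through the carbonyl and the carbinol carbon.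
- **Forward key step:** Ni(cod)2 (zerovalent nickel) with a chiral phosphine would couple the carbonyl of A1 with A2 by oxidative cyclization. β-Carbon elimination would break one of the two enantiotopic acyl–CH2 bonds, and reductive elimination would close (S)-5-(tert-butyldimethylsilyloxy)-5-nonadecylcyclohex-2-en-1-one A3. Desilylation of A3 would give 14.
- **In its favour:** ring, enone and stereocentre would arise in one catalytic operation, and either enantiomer would be open through the ligand. On step economy (about half the length) and on flexibility it is the better plan.
- **Against it here:** this insertion is established for disubstituted alkynes, whereas A2 tends to oligomerize on zerovalent nickel, and the target needs exactly the unsubstituted two-carbon unit. The catalyst would have to tell apart two acyl–CH2 bonds that differ only through a remote carbon bearing silyloxy against a linear alkyl group. The β-silyloxy ketone motif of A1 and A3 also invites β-oxygen elimination.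
- **Comparison:** on structure, the chosen plan inherits the stereocentre from 1, while the alternative stakes it on one enantio-determining C–C cleavage. On mechanism, one SN2 opening with a single sensible regiochemistry stands against a three-stage metallacycle sequence with a competing path at each stage. The two plans are equal in exposing the free β-hydroxy enone only at the very end.

Alternative 2: The C5–O bond of 14 is traced to a C–B bond and the C2=C3 double bond is saturated. This leads to 3-nonadecylcyclohex-2-en-1-one A4, whose β-carbon is the future C5.
- **Forward key step:** CuCl, NaOtBu and a chiral bisphosphine of the P-stereogenic quinoxaline type would generate a monovalent copper boryl complex from bis(pinacolato)diboron A5. The boryl group of A5 would be delivered to the β-carbon of A4 to give (R)-3-nonadecyl-3-(4,4,5,5-tetramethyl-1,3,2-dioxaborolan-2-yl)cyclohexan-1-one A6. Stereoretentive oxidation of the C–B bond of A6 (NaBO3) would give (S)-3-hydroxy-3-nonadecylcyclohexan-1-one A7. Dehydrogenation of A7 on the side remote from the carbinol (regioselective enolization, then Saegusa–Ito oxidation with Pd(OAc)2, divalent palladium) would complete 14.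
- **In its favour:** A4 should follow in one or two steps from 3-ethoxycyclohex-2-en-1-one A8 and 1-bromononadecane A9 (magnesium insertion, 1,2-addition and acidic transposition, a Stork–Danheiser sequence), and conjugate borylation of β-substituted cyclic enones to tertiary boronates such as A6 is a documented reaction class. About five steps would suffice, so on step economy it is clearly the better plan. It is the equal of the chosen plan in drawing the chain from a commercial long-chain bromide, here A9.
- **Against it here:** the catalyst must distinguish the faces of a β-carbon whose substituents are a ring CH2 and a long flexible chain, so enantiopurity is not assured in advance. The last stage is the weak point: A7 is a β-hydroxy ketone, and any enolate formed towards the carbinol would expel the tertiary oxygen or open the ring. The hydroxyl would probably need protection, costing two steps.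
- **Comparison:** on structure, the chosen plan fixes carbonyl and alkene positions through three pre-existing oxygens, whereas here an enolization decides them. On mechanism, an enantioface-selective borylcupration plus two oxidations stands against a stereochemically silent substitution.

Alternative 3: The C1–O bond is strategic. 14 is traced to (1S,5S)-5-hydroxy-5-nonadecylcyclohex-2-en-1-yl pivalate A12. Its ester C1–O bond is cut to sodium pivalate A11 and racemic 1-nonadecyl-2,4-dioxabicyclo[3.3.1]non-6-en-3-one A10, a bridged cyclic carbonate that spans the secondary allylic and the tertiary oxygen.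
- **Forward key step:** Pd2(dba)3 (zerovalent palladium) with the C2-symmetric bis(2-diphenylphosphinobenzamide) ligand from trans-cyclohexane-1,2-diamine would ionize both enantiomers of A10. Loss of carbon dioxide would leave an allyl–palladium species with a mirror plane through C2 and C5. A11 would attack one enantiotopic terminus on the face away from the metal to give A12. Ester cleavage and allylic oxidation would then give 14.
- **In its favour:** both enantiomers of a racemate would be funnelled into one product, and carboxylate additions to cyclic meso allyl complexes with this ligand class are a documented route to high selectivity. A12 has the same differentiation of secondary allylic and tertiary oxygen that the chosen route reaches in 13. The endgame is therefore the equal of the chosen one, including the final allylic oxidation.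
- **Against it here:** A10 must first be made with the tertiary and secondary oxygens cis, which needs a diastereoselective sequence of its own. The tertiary alkoxide released on decarboxylation is a base and a competing nucleophile. The C5 substituents sit over the allyl unit, so their effect on the chiral pocket is hard to foresee.
- **Comparison:** on structure, the chosen plan secures C5 by inheritance. The alternative secures it indirectly, through the choice of allyl terminus, and only after the C1 stereocentre is destroyed by oxidation. On mechanism, a catalyst-controlled desymmetrization of a meso intermediate stands against a substrate-defined substitution. On step economy the alternative would probably be a few steps shorter, and it is the better plan if both enantiomers of 14 are wanted.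

Key step: step 6

Remark on the chemistry: the quinic C5 oxygen is carried as a tert-butyldiphenylsilyl ether and not as the tert-butyldimethylsilyl ether, because it must outlast the aqueous acid that removes the cis-fused acetonide in step 7, where the dimethyl analogue would be borderline; skeleton, key bond and configurations are unchanged, intermediates are named in quinic numbering (C1 quaternary, C3/C4 cis-diol, C5 lactone-forming carbinol, C7 exocyclic carbon), and CIP descriptors change with substituent priority although no stereocentre is touched.

## Steps

Step 1
Reactants: 1 (−)-quinic acid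
Product: 2 3,4-O-isopropylidene-1,5-quinic lactone, (1S,3R,4R,5R) in quinic numbering
Conditions: Me2C(OMe)2, TsOH·H2O (cat.), acetone, reflux
Reagents that add atoms: 2,2-dimethoxypropane, COC(C)(C)OC
Why: Acid-catalysed transketalization places the isopropylidene group on the only cis-vicinal diol (O3/O4), and the carboxyl lactonizes onto the cis-disposed O5 (γ-lactone), both under thermodynamic control; no stereocentre is touched.

Step 2
Reactants: 2 3,4-O-isopropylidene-1,5-quinic lactone
Product: 3 (1R,3R,4S,5R)-1-(hydroxymethyl)-3,4-O-isopropylidenecyclohexane-1,3,4,5-tetrol (quinic numbering)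
Conditions: NaBH4, EtOH, 0 °C → rt; aq. NH4Cl
Reagents that add atoms: none
Why: Hydride reduction of a lactone activated by its α-hydroxyl and ring strain; NaBH4 in ethanol suffices, spares the acetonide, and releases O5 as a free secondary alcohol and the former carboxyl carbon as CH2OH.

Step 3
Reactants: 3 (1R,3R,4S,5R)-1-(hydroxymethyl)-3,4-O-isopropylidenecyclohexane-1,3,4,5-tetrol
Product: 4 (1R,3R,4S,5R)-3,4-O-isopropylidene-1-[(p-toluenesulfonyloxy)methyl]cyclohexane-1,3,4,5-tetrol (quinic numbering)
Conditions: TsCl (1.1 equiv), pyridine, CH2Cl2, 0 °C
Reagents that add atoms: p-toluenesulfonyl chloride, Cc1ccc(cc1)S(Cl)(=O)=O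
Why: Chemoselective sulfonylation: the primary hydroxyl reacts much faster than the ring secondary hydroxyl at 0 °C, the tertiary one is inert, and near-stoichiometric reagent limits double sulfonylation.

Step 4
Reactants: 4 (1R,3R,4S,5R)-3,4-O-isopropylidene-1-[(p-toluenesulfonyloxy)methyl]cyclohexane-1,3,4,5-tetrol
Product: 5 (1S,3R,4R,5R)-5-O-(tert-butyldiphenylsilyl)-3,4-O-isopropylidene-1-[(p-toluenesulfonyloxy)methyl]cyclohexane-1,3,4,5-tetrol (quinic numbering)
Conditions: TBDPSCl, imidazole, DMF, rt → 40 °C
Reagents that add atoms: tert-butyl(chloro)diphenylsilane, CC(C)(C)[Si](Cl)(c1ccccc1)c1ccccc1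
Why: Imidazole-promoted silylation of the secondary hydroxyl; the tertiary hydroxyl is too hindered for the bulky chlorosilane, imidazole is too weak a base to displace the sulfonate, and blocking O5 stops it from later closing a bridged ether onto C7.

Step 5
Reactants: 5 (1S,3R,4R,5R)-5-O-(tert-butyldiphenylsilyl)-3,4-O-isopropylidene-1-[(p-toluenesulfonyloxy)methyl]cyclohexane-1,3,4,5-tetrol
Product: 6 spiro-epoxide, (1S,3R,4R,5R)-1,7-anhydro-5-O-(tert-butyldiphenylsilyl)-1-(hydroxymethyl)-3,4-O-isopropylidenecyclohexane-1,3,4,5-tetrol (quinic numbering; oxirane formed by O1 and C7)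
Conditions: K2CO3, MeOH, rt
Reagents that add atoms: none
Why: Intramolecular Williamson etherification (3-exo-tet): the tertiary alkoxide displaces the primary sulfonate at C7, so the C1–O bond and the configuration at C1 are untouched; silyl ether and acetonide are stable to K2CO3 in methanol.

Step 6
Reactants: 6 spiro-epoxide (quinic numbering, 3,4-O-isopropylidene, 5-O-tert-butyldiphenylsilyl); 7 1-bromooctadecane
Product: 9 (1S,3R,4R,5R)-5-O-(tert-butyldiphenylsilyl)-3,4-O-isopropylidene-1-nonadecylcyclohexane-1,3,4,5-tetrol (quinic numbering), via octadecylmagnesium bromide 8 (not isolated)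
Conditions: 7 (2 equiv), Mg, I2 (cat.), THF, reflux; then CuI (10 mol %), THF, −30 °C; 6, −30 → 0 °C; aq. NH4Cl
Reagents that add atoms: none
Why: Grignard reagent 8 transmetalates to CuI to give the cuprate [R2Cu]MgBr (monovalent copper, R = octadecyl), which attacks the oxirane CH2 of 6 from the side opposite the C–O bond in an SN2 fashion; the resulting trivalent copper alkyl reductively eliminates, forming the C1′–C2′ bond, releasing the tertiary alkoxide as its bromomagnesium salt (ROMgBr) and returning monovalent copper to the cycle. The closest known reaction type is the copper-catalysed opening of terminal and 2,2-disubstituted epoxides by alkyl Grignard reagents at the primary carbon. No ring is closed and no stereocentre is created: the C1–O bond is never broken, so the configuration of quinic C1, the future C5 of 14, is carried through unchanged. The step needs regioselectivity for CH2 over the quaternary oxirane carbon, which the fully substituted spiro centre enforces sterically. It also needs substitution to outrun MgBr2-induced isomerization or bromide opening of the oxirane, which catalytic copper, THF and low temperature favour. Compound 6 has no acidic hydrogen, and its acetonide and silyl ether are inert to carbanions, so only the strained ring reacts.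

Step 7
Reactants: 9 (1S,3R,4R,5R)-5-O-(tert-butyldiphenylsilyl)-3,4-O-isopropylidene-1-nonadecylcyclohexane-1,3,4,5-tetrol
Product: 10 (1S,3R,4R,5R)-5-O-(tert-butyldiphenylsilyl)-1-nonadecylcyclohexane-1,3,4,5-tetrol (quinic numbering; 1-OH, 3-OH and 4-OH free)
Conditions: AcOH–H2O–THF (4:1:1), 60 °C
Reagents that add atoms: none
Why: Acid-catalysed acetal hydrolysis, with THF added to keep the waxy substrate in solution; the tert-butyldiphenylsilyl ether tolerates warm aqueous acetic acid, and only acetal C–O bonds are cleaved, so C3 and C4 keep their oxygens and configurations.

Step 8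
Reactants: 10 (1S,3R,4R,5R)-5-O-(tert-butyldiphenylsilyl)-1-nonadecylcyclohexane-1,3,4,5-tetrol
Product: 11 (1S,3R,4R,5R)-5-O-(tert-butyldiphenylsilyl)-1-nonadecyl-3,4-O-thiocarbonylcyclohexane-1,3,4,5-tetrol (quinic numbering; cyclic thionocarbonate on O3/O4)
Conditions: 1,1'-thiocarbonyldiimidazole, toluene, 90 °C
Reagents that add atoms: 1,1'-thiocarbonyldiimidazole, S=C(n1ccnc1)n1ccnc1
Why: Thiocarbonylation: the less hindered 3-OH is thioacylated and the cis 4-OH closes the five-membered cyclic thiocarbonate, while the tertiary 1-OH is too hindered to react.

Step 9
Reactants: 11 (1S,3R,4R,5R)-5-O-(tert-butyldiphenylsilyl)-1-nonadecyl-3,4-O-thiocarbonylcyclohexane-1,3,4,5-tetrol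
Product: 12 (1S,5R)-5-(tert-butyldiphenylsilyloxy)-1-nonadecylcyclohex-3-en-1-ol
Conditions: P(OMe)3, 110 °C
Reagents that add atoms: none
Why: Corey–Winter olefination: the phosphite abstracts sulfur, and the resulting 1,3-dioxolan-2-ylidene undergoes stereospecific syn cycloreversion with loss of CO2, turning the cis-diol carbons into the ring alkene; the silyl ether and the remote tertiary alcohol are spectators.

Step 10
Reactants: 12 (1S,5R)-5-(tert-butyldiphenylsilyloxy)-1-nonadecylcyclohex-3-en-1-ol
Product: 13 (1R,5S)-5-nonadecylcyclohex-2-ene-1,5-diol (hydroxyls trans)
Conditions: TBAF, THF, 0 °C → rt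
Reagents that add atoms: none
Why: Fluoride-induced Si–O cleavage driven by the strong Si–F bond; alkene and tertiary alcohol are unaffected, and no carbonyl is yet present that could suffer under the basic fluoride.

Step 11
Reactants: 13 (1R,5S)-5-nonadecylcyclohex-2-ene-1,5-diol
Product: 14 (S)-5-hydroxy-5-nonadecylcyclohex-2-en-1-one
Conditions: MnO2 (activated), CH2Cl2, rt
Reagents that add atoms: none
Why: Selective oxidation of the allylic secondary alcohol by activated MnO2 under neutral heterogeneous conditions; the tertiary alcohol cannot be oxidized, the stereocentre is not involved, and the mildness spares the dehydration-prone β-hydroxy enone.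

## Compound list

1 | (−)-quinic acid, (1S,3R,4S,5R)-1,3,4,5-tetrahydroxycyclohexane-1-carboxylic acid | OC(=O)[C@]1(O)C[C@@H](O)[C@@H](O)[C@H](O)C1 | starting material
2 | 3,4-O-isopropylidene-1,5-quinic lactone, (1S,3R,4R,5R) in quinic numbering | O=C3[C@]1(O)C[C@H]2OC(C)(C)O[C@H]2[C@H](O3)C1 | intermediate
3 | (1R,3R,4S,5R)-1-(hydroxymethyl)-3,4-O-isopropylidenecyclohexane-1,3,4,5-tetrol (quinic numbering) | OC[C@]1(O)C[C@H]2OC(C)(C)O[C@H]2[C@H](O)C1 | intermediate
4 | (1R,3R,4S,5R)-3,4-O-isopropylidene-1-[(p-toluenesulfonyloxy)methyl]cyclohexane-1,3,4,5-tetrol (quinic numbering) | Cc3ccc(cc3)S(=O)(=O)OC[C@]1(O)C[C@H]2OC(C)(C)O[C@H]2[C@H](O)C1 | intermediate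
5 | (1S,3R,4R,5R)-5-O-(tert-butyldiphenylsilyl)-3,4-O-isopropylidene-1-[(p-toluenesulfonyloxy)methyl]cyclohexane-1,3,4,5-tetrol (quinic numbering) | Cc3ccc(cc3)S(=O)(=O)OC[C@]1(O)C[C@H]2OC(C)(C)O[C@H]2[C@H](O[Si](c4ccccc4)(c5ccccc5)C(C)(C)C)C1 | intermediate
6 | spiro-epoxide, (1S,3R,4R,5R)-1,7-anhydro-5-O-(tert-butyldiphenylsilyl)-1-(hydroxymethyl)-3,4-O-isopropylidenecyclohexane-1,3,4,5-tetrol (quinic numbering) | C1O[C@]12C[C@H]3OC(C)(C)O[C@H]3[C@H](O[Si](c4ccccc4)(c5ccccc5)C(C)(C)C)C2 | intermediate
7 | 1-bromooctadecane | CCCCCCCCCCCCCCCCCCBr | starting material
8 | octadecylmagnesium bromide | CCCCCCCCCCCCCCCCCC[Mg]Br | intermediate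
9 | (1S,3R,4R,5R)-5-O-(tert-butyldiphenylsilyl)-3,4-O-isopropylidene-1-nonadecylcyclohexane-1,3,4,5-tetrol (quinic numbering) | CCCCCCCCCCCCCCCCCCC[C@]1(O)C[C@H]2OC(C)(C)O[C@H]2[C@H](O[Si](c3ccccc3)(c4ccccc4)C(C)(C)C)C1 | intermediate
10 | (1S,3R,4R,5R)-5-O-(tert-butyldiphenylsilyl)-1-nonadecylcyclohexane-1,3,4,5-tetrol (quinic numbering) | CCCCCCCCCCCCCCCCCCC[C@]1(O)C[C@@H](O)[C@@H](O)[C@H](O[Si](c2ccccc2)(c3ccccc3)C(C)(C)C)C1 | intermediate
11 | (1S,3R,4R,5R)-5-O-(tert-butyldiphenylsilyl)-1-nonadecyl-3,4-O-thiocarbonylcyclohexane-1,3,4,5-tetrol (quinic numbering) | CCCCCCCCCCCCCCCCCCC[C@]1(O)C[C@H]2OC(=S)O[C@H]2[C@H](O[Si](c3ccccc3)(c4ccccc4)C(C)(C)C)C1 | intermediate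
12 | (1S,5R)-5-(tert-butyldiphenylsilyloxy)-1-nonadecylcyclohex-3-en-1-ol | CCCCCCCCCCCCCCCCCCC[C@]1(O)CC=C[C@H](O[Si](c2ccccc2)(c3ccccc3)C(C)(C)C)C1 | intermediate
13 | (1R,5S)-5-nonadecylcyclohex-2-ene-1,5-diol | CCCCCCCCCCCCCCCCCCC[C@]1(O)CC=C[C@H](O)C1 | intermediate
14 | (S)-5-hydroxy-5-nonadecylcyclohex-2-en-1-one | CCCCCCCCCCCCCCCCCCC[C@]1(O)CC=CC(=O)C1 | target

## Step count and least certain steps

Total step count: 11 (the Grignard reagent 8 is generated and consumed within step 6). Longest linear sequence: 11 steps, from 1 to 14.

Step 6 (key step). The most likely failure is a Lewis-acid process outrunning the copper-mediated substitution: MgBr2 can induce a 1,2-shift (Meinwald-type isomerization) of the 2,2-disubstituted oxirane or open it with bromide. Substitution may also be slow because the CH2 is flanked by a quaternary centre, and the long-chain Grignard reagent may form sluggishly with Wurtz coupling. Fallback: from 6, the oxirane is opened at CH2 with lithium octadec-1-yn-1-ide, made from commercial 1-octadecyne and n-BuLi, in the presence of BF3·OEt2 (THF, −78 °C; Yamaguchi–Hirao alkynylation), a magnesium-free carbon nucleophile delivered at low temperature. This gives (1S,3R,4R,5R)-5-O-(tert-butyldiphenylsilyl)-3,4-O-isopropylidene-1-(nonadec-2-yn-1-yl)cyclohexane-1,3,4,5-tetrol F1. Hydrogenation of the triple bond (H2, Pd/C, EtOAc) then returns to the route at 9.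

Step 7. The risk is partial loss of the silyl ether alongside the acetonide, or incomplete acetal cleavage because the bulky neighbouring silyl ether shields the dioxolane; prolonged heating in acid could also ionize the tertiary alcohol. Fallback: from 9, both protecting groups are removed on purpose (TBAF, THF; then 2 M HCl–THF, rt) to give the free tetrol (3R,5R)-1-nonadecylcyclohexane-1,3,4,5-tetrol F2, which keeps the ring configuration of 1. The thiocarbonate is then closed only on the cis 3,4-pair, since the trans 4,5-pair would need a strained trans-fused ring (1,1'-thiocarbonyldiimidazole, 1.05 equiv, THF, rt), giving (1R,3R,4S,5R)-1-nonadecyl-3,4-O-thiocarbonylcyclohexane-1,3,4,5-tetrol F3 with free 1-OH and 5-OH. Fragmentation under the mild Corey–Hopkins variant (1,3-dimethyl-2-phenyl-1,3,2-diazaphospholidine, THF, 40 °C) returns to the route at 13.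

Step 9. The thermal cycloreversion may be slow next to the bulky silyl ether, and long heating in phosphite may phosphitylate or eliminate the free tertiary hydroxyl. Fallback: from 10, a Garegg–Samuelsson deoxygenation (PPh3, imidazole, I2, toluene, reflux) converts the diol directly into the alkene. Its mechanism is ionic and unrelated: iodide displaces one activated hydroxyl and reductive anti-elimination of the iodo-oxyphosphonium pair follows. It makes no new compound and returns to the route at 12.

Step 11. The risk is loss of water from the β-hydroxy enone as it forms, on acidic or basic sites of the oxidant or during concentration, followed by aromatization; oxidation of a pseudoaxial allylic alcohol may also be slow. Fallback: from 9, the carbonyl is installed before the alkene. Desilylation (TBAF, THF) gives (1R,3R,4S,5R)-3,4-O-isopropylidene-1-nonadecylcyclohexane-1,3,4,5-tetrol F4. Oxidation (Dess–Martin periodinane, NaHCO3, CH2Cl2) gives the ketone (2R,3R,5S)-5-hydroxy-2,3-(isopropylidenedioxy)-5-nonadecylcyclohexan-1-one F5. Reductive cleavage of the α C–O bond with SmI2 (THF–MeOH, −78 °C), the acetal leaving as acetone, gives (3R,5S)-3,5-dihydroxy-5-nonadecylcyclohexan-1-one F6. Mesylation of the secondary hydroxyl with E1cB elimination (MsCl, Et3N, CH2Cl2, −20 °C) returns to the route at 14.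

## Further compounds

F1 | step 6 | (1S,3R,4R,5R)-5-O-(tert-butyldiphenylsilyl)-3,4-O-isopropylidene-1-(nonadec-2-yn-1-yl)cyclohexane-1,3,4,5-tetrol (quinic numbering) | CCCCCCCCCCCCCCCCC#CC[C@]1(O)C[C@H]2OC(C)(C)O[C@H]2[C@H](O[Si](c3ccccc3)(c4ccccc4)C(C)(C)C)C1
F2 | step 7 | (3R,5R)-1-nonadecylcyclohexane-1,3,4,5-tetrol, ring configuration of 1 (O1, O3, O4 cis, O5 trans) | CCCCCCCCCCCCCCCCCCC[C@]1(O)C[C@@H](O)[C@@H](O)[C@H](O)C1
F3 | step 7 | (1R,3R,4S,5R)-1-nonadecyl-3,4-O-thiocarbonylcyclohexane-1,3,4,5-tetrol (quinic numbering; 1-OH and 5-OH free) | CCCCCCCCCCCCCCCCCCC[C@]1(O)C[C@H]2OC(=S)O[C@H]2[C@H](O)C1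
F0 | step 9 | none | none
F4 | step 11 | (1R,3R,4S,5R)-3,4-O-isopropylidene-1-nonadecylcyclohexane-1,3,4,5-tetrol (quinic numbering) | CCCCCCCCCCCCCCCCCCC[C@]1(O)C[C@H]2OC(C)(C)O[C@H]2[C@H](O)C1
F5 | step 11 | (2R,3R,5S)-5-hydroxy-2,3-(isopropylidenedioxy)-5-nonadecylcyclohexan-1-one | CCCCCCCCCCCCCCCCCCC[C@]1(O)C[C@H]2OC(C)(C)O[C@H]2C(=O)C1
F6 | step 11 | (3R,5S)-3,5-dihydroxy-5-nonadecylcyclohexan-1-one | CCCCCCCCCCCCCCCCCCC[C@]1(O)C[C@@H](O)CC(=O)C1
A1 | alternative 1 | 3-(tert-butyldimethylsilyloxy)-3-nonadecylcyclobutan-1-one | CCCCCCCCCCCCCCCCCCCC1(O[Si](C)(C)C(C)(C)C)CC(=O)C1
A2 | alternative 1 | acetylene | C#C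
A3 | alternative 1 | (S)-5-(tert-butyldimethylsilyloxy)-5-nonadecylcyclohex-2-en-1-one | CCCCCCCCCCCCCCCCCCC[C@]1(O[Si](C)(C)C(C)(C)C)CC=CC(=O)C1
A4 | alternative 2 | 3-nonadecylcyclohex-2-en-1-one | CCCCCCCCCCCCCCCCCCCC1=CC(=O)CCC1
A5 | alternative 2 | bis(pinacolato)diboron | CC1(C)OB(OC1(C)C)B1OC(C)(C)C(C)(C)O1
A6 | alternative 2 | (R)-3-nonadecyl-3-(4,4,5,5-tetramethyl-1,3,2-dioxaborolan-2-yl)cyclohexan-1-one | CCCCCCCCCCCCCCCCCCC[C@]1(B2OC(C)(C)C(C)(C)O2)CCCC(=O)C1
A7 | alternative 2 | (S)-3-hydroxy-3-nonadecylcyclohexan-1-one | CCCCCCCCCCCCCCCCCCC[C@]1(O)CCCC(=O)C1
A8 | alternative 2 | 3-ethoxycyclohex-2-en-1-one | CCOC1=CC(=O)CCC1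
A9 | alternative 2 | 1-bromononadecane | CCCCCCCCCCCCCCCCCCCBr
A10 | alternative 3 | racemic 1-nonadecyl-2,4-dioxabicyclo[3.3.1]non-6-en-3-one | CCCCCCCCCCCCCCCCCCCC12CC=CC(C1)OC(=O)O2
A11 | alternative 3 | sodium pivalate | [Na+].CC(C)(C)C([O-])=O
A12 | alternative 3 | (1S,5S)-5-hydroxy-5-nonadecylcyclohex-2-en-1-yl pivalate | CCCCCCCCCCCCCCCCCCC[C@]1(O)CC=C[C@@H](OC(=O)C(C)(C)C)C1
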